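## Retrosynthetic overview

1. Ring C is closed last: the C2–O1 bond comes from an enantioselective, chalcone-isomerase-type 6-endo oxa-Michael closure of the free 2',4'-dihydroxychalcone, which sets C2 (S), the only stereocenter.
2. The chalcone Cα=Cβ bond comes from a protecting-group-free Claisen–Schmidt condensation of 3-prenylresacetophenone with 2,2-dimethylchromene-6-carbaldehyde.
3. Ring D comes from oxidative cyclisation of 4-hydroxy-3-prenylbenzaldehyde (hydride abstraction, ortho-quinone methide, oxa-6π closure), done before coupling so the ring A prenylphenol never meets the oxidant.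
4. Both prenyl groups come from direct phenoxide C-prenylation of 2,4-dihydroxyacetophenone and 4-hydroxybenzaldehyde with prenyl bromide.
5. Ring order: rings A and B are bought, ring D is formed in step 3, ring C in step 5.

The thiourea pseudoenantiomer in step 5 is the one that delivers the phenol oxygen to the Si face of C-beta (giving 2S). This is checked on the first batch by CD and chiral HPLC.

## Route

Step 1
Reactants: 1 2,4-dihydroxyacetophenone; 2 prenyl bromide (1-bromo-3-methylbut-2-ene)
Product: 3 1-[2,4-dihydroxy-3-(3-methylbut-2-en-1-yl)phenyl]ethan-1-one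
Conditions: KOH (1.1 equiv), H2O, 0 °C → rt, 16 h; chromatography to remove the 5-prenyl isomer and O-prenyl ether; unreacted 1 recycled
Reagents that add atoms: prenyl bromide (2), CC(C)=CCBr
Why: Phenoxide C-alkylation (Friedel–Crafts-type allylation, the laboratory counterpart of an aromatic prenyltransferase) in water, where solvation of the phenoxide oxygen favours attack through carbon and C3, flanked by both oxygens, is the most nucleophilic ring position; no stereocenter is formed.

Step 2
Reactants: 4 4-hydroxybenzaldehyde; 2 prenyl bromide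
Product: 5 4-hydroxy-3-(3-methylbut-2-en-1-yl)benzaldehyde
Conditions: KOH (1.1 equiv), H2O, rt, 24 h; the neutral O-prenyl ether is removed by extraction before acidification, then chromatography
Reagents that add atoms: prenyl bromide (2), CC(C)=CCBr
Why: The same phenoxide C-alkylation, here with only the two equivalent positions ortho to the OH available, so a single C-prenyl isomer forms; no stereocenter is formed.

Step 3
Reactants: 5 4-hydroxy-3-(3-methylbut-2-en-1-yl)benzaldehyde
Product: 7 2,2-dimethyl-2H-chromene-6-carbaldehyde, via ortho-quinone methide 6 (not isolated)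
Conditions: DDQ (1.1 equiv), PhMe, 80 °C, 1–2 h; filter off the hydroquinone, short silica plug
Reagents that add atoms: none
Why: DDQ dehydrogenation of an ortho-prenylphenol, in which hydride abstraction from the benzylic-allylic CH2 gives ortho-quinone methide 6 and this closes by oxa-6π electrocyclisation to the 2H-chromene, mirroring the oxidative prenyl cyclisation of the biosynthesis; the aldehyde is inert to DDQ and no stereocenter is formed.

Step 4
Reactants: 3 1-[2,4-dihydroxy-3-(3-methylbut-2-en-1-yl)phenyl]ethan-1-one; 7 2,2-dimethyl-2H-chromene-6-carbaldehyde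
Product: 9 (2E)-1-[2,4-dihydroxy-3-(3-methylbut-2-en-1-yl)phenyl]-3-(2,2-dimethyl-2H-chromen-6-yl)prop-2-en-1-one, via aldol adduct 8 (not isolated)
Conditions: KOH (50% aq., 12 equiv), EtOH, 0 °C → rt, 36 h, N2, dark; then 1 M HCl, 0 °C, to pH 5
Reagents that add atoms: none
Why: Claisen–Schmidt crossed aldol condensation, in which aldehyde 7 cannot enolise, excess hydroxide enolises the acetyl group of the bis-phenoxide of 3, and E1cB loss of water from aldol 8 gives the conjugated E-enone, which stays ring-open as its phenoxide in strong base; the carbinol stereocenter of 8 is destroyed on dehydration.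

Step 5
Reactants: 9 (2E)-1-[2,4-dihydroxy-3-(3-methylbut-2-en-1-yl)phenyl]-3-(2,2-dimethyl-2H-chromen-6-yl)prop-2-en-1-one
Product: 10 (2S)-7-hydroxy-8-(3-methylbut-2-en-1-yl)-2-(2,2-dimethyl-2H-chromen-6-yl)-2,3-dihydro-4H-chromen-4-one
Conditions: quinidine- or quinine-derived N-[3,5-bis(trifluoromethyl)phenyl]-N'-(9-epi-6'-methoxycinchonan-9-yl)thiourea (15 mol%, pseudoenantiomer giving the (2S) product), PhMe/CH2Cl2 4:1, −10 °C, 72–96 h, stopped at about 75% conversion; AcOH quench, cold silica filtration, recovered 9 recycled; ee raised by recrystallisation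
Reagents that add atoms: none
Why: Proposed new method: an enantioselective 6-endo-trig intramolecular oxa-Michael addition (chalcone-isomerase-type) run directly on the unactivated, unprotected chalcone, in which the thiourea hydrogen-bonds the enone carbonyl in place of the internal 2'-OH···O=C bond while the quinuclidine nitrogen acts as general base on the 2'-OH and delivers its oxygen to the Si face of C-beta, so that C2 is formed as S under kinetic control (the reaction is stopped before the retro-Michael equilibrium erodes ee, and the less nucleophilic, more acidic 4'-OH can only slow turnover by binding the amine); the closest known reaction type is the cinchona-thiourea-catalysed asymmetric oxa-Michael cyclisation of 2-hydroxyaryl alkylidene beta-ketoesters and of simple 2'-hydroxychalcones to flavanones.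

## Compound list

1 | 2,4-dihydroxyacetophenone | CC(=O)c1ccc(O)cc1O | starting material
2 | prenyl bromide (1-bromo-3-methylbut-2-ene) | CC(C)=CCBr | starting material
3 | 1-[2,4-dihydroxy-3-(3-methylbut-2-en-1-yl)phenyl]ethan-1-one | CC(=O)c1ccc(O)c(CC=C(C)C)c1O | intermediate
4 | 4-hydroxybenzaldehyde | O=Cc1ccc(O)cc1 | starting material
5 | 4-hydroxy-3-(3-methylbut-2-en-1-yl)benzaldehyde | CC(C)=CCc1cc(C=O)ccc1O | intermediate
6 | ortho-quinone methide, 3-(3-methylbut-2-en-1-ylidene)-4-oxocyclohexa-1,5-diene-1-carbaldehyde (exocyclic alkene geometry not defined, transient) | O=CC1=CC(=CC=C(C)C)C(=O)C=C1 | intermediate (not isolated)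
7 | 2,2-dimethyl-2H-chromene-6-carbaldehyde | CC1(C)C=Cc2cc(C=O)ccc2O1 | intermediate
8 | aldol adduct, 1-[2,4-dihydroxy-3-(3-methylbut-2-en-1-yl)phenyl]-3-(2,2-dimethyl-2H-chromen-6-yl)-3-hydroxypropan-1-one (racemic) | CC(C)=CCc1c(O)ccc(C(=O)CC(O)c2ccc3c(c2)C=CC(C)(C)O3)c1O | intermediate (not isolated)
9 | (2E)-1-[2,4-dihydroxy-3-(3-methylbut-2-en-1-yl)phenyl]-3-(2,2-dimethyl-2H-chromen-6-yl)prop-2-en-1-one | CC(C)=CCc1c(O)ccc(C(=O)/C=C/c2ccc3c(c2)C=CC(C)(C)O3)c1O | intermediate
10 | (2S)-7-hydroxy-8-(3-methylbut-2-en-1-yl)-2-(2,2-dimethyl-2H-chromen-6-yl)-2,3-dihydro-4H-chromen-4-one | CC(C)=CCc1c(O)ccc2c1O[C@H](c1ccc3c(c1)C=CC(C)(C)O3)CC2=O | target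

## Summary

Total step count: 5. Longest linear sequence: 4 steps (4 → 5 → 7 → 9 → 10).

Three steps most likely to fail:

Step 5 (asymmetric ring C closure). The enone is unactivated and carries a donor aryl group, the 4'-OH is free, and the closure is reversible, so rate and ee may both be low. The fallback sets out from 9 and comes back at 10, replacing asymmetric catalysis by resolution with recycling. Compound 9 is cyclised without stereocontrol (NaOAc, EtOH, reflux) to the racemic flavanone F1. F1 is separated by preparative chiral SFC (amylose tris(3,5-dimethylphenylcarbamate) phase, CO2/MeOH) into 10 and the (2R)-enantiomer F2. F2 is returned to the NaOAc conditions, where retro-oxa-Michael opening and re-closure convert it back to F1, so the material is funnelled to 10 over repeated cycles.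

Step 1 (direct C3-prenylation of 1). The yield is expected to be low (about 30%) with 5-prenyl, O-prenyl and diprenyl by-products. The fallback sets out from 1 and comes back at 3, replacing direct C-alkylation by O-alkylation and sigmatropic transfer. The non-chelated 4-OH of 1 is alkylated with 3-chloro-3-methylbut-1-yne (K2CO3, KI, CuI cat., acetone, reflux) to the propargyl ether F3. Semihydrogenation (H2, Pd/CaCO3 poisoned with Pb(OAc)2, quinoline, EtOAc) gives the 1,1-dimethylallyl ether F4. Aromatic Claisen rearrangement (N,N-diethylaniline, 140 °C) transfers the allyl unit with inversion to C3, the position favoured by the bond fixation of the chelated 2-OH/C=O unit, and gives 3.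

Step 4 (condensation of the unprotected dihydroxyacetophenone). Enolising a bis-phenoxide is slow and conversion may stall. The fallback sets out from 3 and comes back at 9, using a protected substrate. The acidic 4-OH of 3 is masked (chloromethyl methyl ether, K2CO3, acetone, rt; the chelated 2-OH does not react) to the MOM ether F5. Condensation of F5 with 7 (KOH, EtOH/H2O, rt) now runs through a mono-phenoxide enolate and gives the MOM-protected chalcone F6. Brief treatment with 3 M HCl in MeOH at rt removes the acetal and gives 9.

## Further compounds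

F1 | step 5 | racemic 7-hydroxy-8-(3-methylbut-2-en-1-yl)-2-(2,2-dimethyl-2H-chromen-6-yl)-2,3-dihydro-4H-chromen-4-one | CC(C)=CCc1c(O)ccc2c1OC(c1ccc3c(c1)C=CC(C)(C)O3)CC2=O
F2 | step 5 | (2R)-7-hydroxy-8-(3-methylbut-2-en-1-yl)-2-(2,2-dimethyl-2H-chromen-6-yl)-2,3-dihydro-4H-chromen-4-one | CC(C)=CCc1c(O)ccc2c1O[C@@H](c1ccc3c(c1)C=CC(C)(C)O3)CC2=O
F3 | step 1 | 1-{2-hydroxy-4-[(2-methylbut-3-yn-2-yl)oxy]phenyl}ethan-1-one | CC(=O)c1ccc(OC(C)(C)C#C)cc1O
F4 | step 1 | 1-{2-hydroxy-4-[(2-methylbut-3-en-2-yl)oxy]phenyl}ethan-1-one | CC(=O)c1ccc(OC(C)(C)C=C)cc1O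
F5 | step 4 | 1-[2-hydroxy-4-(methoxymethoxy)-3-(3-methylbut-2-en-1-yl)phenyl]ethan-1-one | CC(=O)c1ccc(OCOC)c(CC=C(C)C)c1O
F6 | step 4 | (2E)-1-[2-hydroxy-4-(methoxymethoxy)-3-(3-methylbut-2-en-1-yl)phenyl]-3-(2,2-dimethyl-2H-chromen-6-yl)prop-2-en-1-one | CC(C)=CCc1c(OCOC)ccc(C(=O)/C=C/c2ccc3c(c2)C=CC(C)(C)O3)c1O
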